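At late times both earlier runs have nearly stopped, and two chemists read that stop differently.

in all of them: starting material 13 mM; free catalyst 1.3 mM

| run | partner | remark | time |
|---|---|---|---|
| red | 0.85 mM | run made earlier |  |
| blue | 4.8 mM | run made earlier |  |
| alder | 1.00 mM |  | 20 min |
| birch | 3.00 mM |  | 20 min |
| cedar | 8.00 mM |  | 20 min |
| elm | 25.0 mM |  | 20 min |

| run | time / min | target / % | starting material / % |
|---|---|---|---|
| red | 1.50 | 5 | 96 |
| red | 3.00 | 2 | 97 |
| red | 6.00 | 4 | 96 |
| red | 10.0 | 4 | 96 |
| red | 20.0 | 7 | 95 |
| blue | 2.00 | 9 | 90 |
| blue | 5.00 | 15 | 80 |
| blue | 10.0 | 21 | 74 |
| blue | 15.0 | 23 | 70 |
| blue | 20.0 | 25 | 72 |

(readings scatter by 1.5 percentage points)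

- "hardly changes" means that all values lie within two and a half points (for a concentration: within two and a half percent of the largest)

- amount of target at the end, in percent of the starting material charged for alder, birch, cedar, elm, in this order
- how that number moves from the first to the last of them (rises all the way / rises, then falls / hardly changes / falls, then rises / falls all the way)

Red ends at 7% target from a partner charge worth 6.54% of the starting material, which both take as the partner being the limiting reagent at one partner per target, within the scatter of 1.5 percentage points. Blue is the quarrel, for it ends at 25% target from a charge worth 36.9%, which is more than the target shows. The first chemist reads this as a balance between starting material and target, a single step running both ways, and expects about 75% target in elm, with the row climbing to the end. The second answers that blue's last two readings of target and starting material fall short of the whole charge by 5 points on average, while red's last pair sums to 102%, so something unseen is taking up target and partner.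

My own reckoning follows the second chemist and works with the fraction of starting material left, not the fraction made. Suppose both steps consume partner and run equally fast at equal amounts, an even race. Partner then drops out of the comparison: for each bit of starting material lost, target gains that bit and loses that bit times target divided by fraction left. This gives a target share equal to the fraction left times the ln of its inverse. At blue's 72% left that is 23.7%, against 25% read. The curve tops out where the fraction left is 36.8%, with target at the same share and over-reaction product at 26.4%. At one partner per target and two per over-reaction product, the partner consumed by that point comes to 11.7 mM. This turning charge, the partner charge at which an even race tops out, lies above cedar's 8.00 mM and below elm's 25.0 mM. So I expect a hump in the row, though this gives its place and not elm's height.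

The forecast sides with the second chemist, holding that “the target takes up a second partner to give an unseen over-product”. It gives 7%, 18%, 33% and 20%, and the shape rises, then falls.

The flask gives 7.07%, 18.0%, 30.9% and 14.2%, the shape rises, then falls, turning at 11 mM against the turning charge of 11.7 mM, with cedar's 54.1% of starting material left above 36.8% and elm's 12.4% below it.

    partner + target → over-reaction product (k = 0.430 /M/s)
    starting material + catalyst intermediate A ⇌ catalyst intermediate B (K = 81.0 /M, k = 3.90 /M/s)
    partner + free catalyst ⇌ catalyst intermediate A (K = 240 /M, k = 7.20 /M/s)
    catalyst intermediate B ⇌ catalyst intermediate C (K = 0.320, k = 7.70 /s)
    catalyst intermediate C → free catalyst + target (k = 0.280 /s)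

The first chemist's single step, with all reacted starting material counted as target, stands nearer in alder and birch, where over-reaction product is 0.289% and 2.47%, less than in cedar or elm. In alder at 2.34 min, partner has a forward half-life of 1.4 min for binding free catalyst, longer than the 0.24 min of catalyst intermediate A in its forward step with starting material. Free catalyst, the resting state in alder, stands at 98.8% at 10.0 min.

The data come from a simulation for an exercise; the scatter is artificial.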